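The plan cuts ring D at the C13–C16 bond. Ring D shows a tertiary hydroxyl on the bridgehead C13 right beside the methylene-bearing C16 (C16=C17), the signature of a C16 alkenyl–metal adding to a ring C ketone at C13. One intramolecular Nozaki–Hiyama–Kishi reaction should therefore form C13–C16, close ring D and set the C13 carbinol centre with the methylene already in place. Its precursor holds rings A, B and C with the lactone, a C13 ketone, a C12 silyloxy group, a 2,3-acetonide, a fluoride-labile C7 ester and a 2-iodoallyl arm on C8. Gibberellic acid supplies rings A to C; opening its ring D is what exposes C12 for oxygenation.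

Key step: step 16

Assumption: gibberellic acid (GA3), a fermentation product sold in bulk, is taken as a commercial starting material, so the route is a relay in which ring D is opened and rebuilt; gibberellane numbering is used, and on ring C β is the face of H9 and of the C15–C16 bridge, α the face of C10.

Step 1
Reactants: 1 gibberellic acid (GA3)
Product: 2 GA3 2-(trimethylsilyl)ethyl ester (C7 ester, all centres as in 1)
Conditions: 2-(trimethylsilyl)ethanol (excess), EDC·HCl, DMAP (cat.), CH2Cl2/THF, 0 °C → rt
Reagents that add atoms: 2-(trimethylsilyl)ethanol, C[Si](C)(C)CCO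
Why: Steglich esterification, in which the carbodiimide activates the C7 acid and DMAP passes the acyl group to the excess primary alcohol, which should outcompete the hindered secondary 3-OH and tertiary 13-OH; no stereocentre is touched.

Step 2
Reactants: 2 GA3 2-(trimethylsilyl)ethyl ester
Product: 4 16-oxo-17-nor ester (ring D 13-hydroxy-16-ketone, ring A unchanged), via 16,17-diol 3 (not isolated)
Conditions: OsO4 (cat.), NaIO4, 2,6-lutidine, dioxane/H2O, rt
Reagents that add atoms: sodium periodate (NaIO4), [Na+].[O-]I(=O)(=O)=O; water, O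
Why: Lemieux–Johnson oxidation, in which OsO4 should dihydroxylate the electron-rich exocyclic C16=C17 bond (open exo face, giving 3) in preference to the ring A C1=C2 bond, which is deactivated by allylic oxygen on both sides, and periodate then cleaves the diol to the 16-ketone, so the C16 centre of 3 does not persist.

Step 3
Reactants: 4 16-oxo-17-nor ester
Product: 5 1β-chloro-3-deoxy-2-ene 16-oxo-17-nor ester
Conditions: PPh3, CCl4, MeCN, 60 °C
Reagents that add atoms: carbon tetrachloride, ClC(Cl)(Cl)Cl
Why: Appel reaction run as an allylic SN2′ substitution, in which chloride should enter at C1 on the β face once the axial 3β-hydroxyl is activated on phosphorus, because direct attack at C3 is shielded by the quaternary C4 and the lactone bridge; the C1 centre (and any 3α-chloro-1-ene from direct displacement) is of no consequence because step 4 runs through one common allyl radical.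

Step 4
Reactants: 5 1β-chloro-3-deoxy-2-ene 16-oxo-17-nor ester
Product: 6 3-deoxy-2-ene 16-oxo-17-nor ester (ring A as in GA5)
Conditions: Bu3SnH, AIBN (cat.), PhH, 80 °C
Reagents that add atoms: none
Why: Radical-chain dehalogenation with tributyltin hydride, in which the C1–C2–C3 allyl radical should accept hydrogen at C1, the terminus away from the quaternary C4, leaving the C2=C3 alkene and creating no stereocentre.

Step 5
Reactants: 6 3-deoxy-2-ene 16-oxo-17-nor ester
Product: 7 13,16-diol (16-OH endo, on the C12 side)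
Conditions: NaBH4, MeOH/THF, −20 → 0 °C
Reagents that add atoms: none
Why: Borohydride reduction of a ketone beside a lactone and an ester, with hydride expected from the open exo (C14) side to give the endo alcohol, although either C16 epimer serves because this centre is destroyed in step 6.

Step 6
Reactants: 7 13,16-diol
Product: 8 13,16-seco keto aldehyde (ring C 13-ketone, CH2CHO on C8)
Conditions: NaIO4, THF/H2O (pH 7), rt
Reagents that add atoms: none
Why: Malaprade glycol cleavage, in which the gauche 13,16-diol forms a cyclic periodate ester that breaks the C13–C16 bond and opens ring D to the C13 ketone and the C16 aldehyde without touching any stereocentre.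

Step 7
Reactants: 8 13,16-seco keto aldehyde
Product: 9 keto alkyne (propargyl on C8)
Conditions: dimethyl (1-diazo-2-oxopropyl)phosphonate, K2CO3, MeOH, 0 °C → rt
Reagents that add atoms: dimethyl (1-diazo-2-oxopropyl)phosphonate, COP(=O)(OC)C(=[N+]=[N-])C(C)=O
Why: Seyferth–Gilbert homologation with the Ohira–Bestmann reagent, whose diazophosphonate anion should add to the aldehyde only (the ring ketone is far less electrophilic) and, after loss of phosphate and N2, give the terminal alkyne C16≡C17; no stereocentre is formed.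

Step 8
Reactants: 9 keto alkyne
Product: 11 2-iodoallyl ketone (CH2C(I)=CH2 on C8), via alkenylborane 10 (not isolated)
Conditions: B-iodo-9-BBN, hexane/CH2Cl2, −20 → 0 °C; then AcOH, 0 °C
Reagents that add atoms: B-iodo-9-borabicyclo[3.3.1]nonane, IB1C2CCCC1CCC2
Why: Haloboration–protonolysis (Markovnikov hydroiodination), in which B–I should add syn across the terminal alkyne with iodine on the internal carbon C16 to give 10 and acetic acid then cleaves the C17–B bond, while the ring A alkene is inert because the borane has no B–H bond.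

Step 9
Reactants: 11 2-iodoallyl ketone
Product: 12 2β,3β-diol
Conditions: OsO4 (cat.), N-methylmorpholine N-oxide, acetone/H2O, rt
Reagents that add atoms: N-methylmorpholine N-oxide, C[N+]1([O-])CCOCC1; water, O
Why: Upjohn dihydroxylation, in which OsO4 adds suprafacially to C2=C3 from the β face (the α face lies under the C19–O lactone bridge) and so sets the cis 2β,3β-diol, while the electron-poor iodoalkene should react far more slowly.

Step 10
Reactants: 12 2β,3β-diol
Product: 13 2β,3β-acetonide
Conditions: 2,2-dimethoxypropane, PPTS (cat.), acetone, rt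
Reagents that add atoms: 2,2-dimethoxypropane, COC(C)(C)OC
Why: Acid-catalysed transketalisation, in which the cis diol closes a five-membered isopropylidene acetal that masks both hydroxyls for the enolate, oxidation and chromium steps; no stereocentre changes.

Step 11
Reactants: 13 2β,3β-acetonide
Product: 14 C13 trimethylsilyl enol ether (C12=C13)
Conditions: LiN(SiMe3)2, Me3SiCl, Et3N, THF, −78 °C
Reagents that add atoms: chlorotrimethylsilane, C[Si](C)(C)Cl
Why: Kinetic enolisation with in situ silylation, in which the hindered amide base should take a proton from C12, the unencumbered methylene, and not from C14, which is neopentyl (next to the quaternary C8).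

Step 12
Reactants: 14 C13 trimethylsilyl enol ether
Product: 16 12β-hydroxy 13-ketone, via silyloxy epoxide 15 (not isolated)
Conditions: dimethyldioxirane (acetone solution), CH2Cl2, −78 → −20 °C; then aq. citric acid, THF, 0 °C
Reagents that add atoms: dimethyldioxirane, CC1(C)OO1
Why: Rubottom oxidation, in which the dioxirane should epoxidise the enol ether on the open β face of ring C (C6 and C10 both lie on the α face) to give 15, whose hydrolytic collapse gives the 12β-hydroxy ketone; this sets C12 opposite to the target, which step 13 corrects.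

Step 13
Reactants: 16 12β-hydroxy 13-ketone
Product: 17 12α-(4-nitrobenzoate) 13-ketone
Conditions: PPh3, DIAD, 4-nitrobenzoic acid, PhMe, 0 °C → rt
Reagents that add atoms: 4-nitrobenzoic acid, O=C(O)c1ccc(cc1)[N+](=O)[O-]
Why: Mitsunobu reaction, in which the carboxylate should displace the phosphorus-activated 12β-oxygen in an SN2 step accelerated by the adjacent carbonyl, inverting C12 to the 12α configuration of the target.

Step 14
Reactants: 17 12α-(4-nitrobenzoate) 13-ketone
Product: 18 12α-hydroxy 13-ketone
Conditions: K2CO3 (cat.), MeOH, 0 °C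
Reagents that add atoms: none
Why: Base-catalysed transesterification (methanolysis) of the activated ester, mild enough to free the 12α-hydroxyl without enolising C12; in the preferred chair of the monocyclic ring C this hydroxyl is equatorial, so no drift back to 12β is expected.

Step 15
Reactants: 18 12α-hydroxy 13-ketone
Product: 19 12α-(tert-butyldimethylsilyloxy) 13-ketone with 2-iodoallyl on C8 (key-step precursor)
Conditions: TBSOTf, 2,6-lutidine, CH2Cl2, −78 → 0 °C
Reagents that add atoms: tert-butyldimethylsilyl trifluoromethanesulfonate, CC(C)(C)[Si](C)(C)OS(=O)(=O)C(F)(F)F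
Why: Silyl triflate silylation of the secondary alcohol, giving a silyl ether that, unlike an ester, should not be cleaved reductively by divalent chromium and that blocks α-ketol isomerisation; C12 is untouched.

Step 16
Reactants: 19 12α-(tert-butyldimethylsilyloxy) 13-ketone with 2-iodoallyl on C8
Product: 22 ring D-closed 13-hydroxy-16-methylene 12α-silyl ether (2,3-acetonide; C7 2-(trimethylsilyl)ethyl ester; key-step product), via alkenylchromium species 20 (not isolated), via chromium alkoxide 21 (not isolated)
Conditions: CrCl2 (excess), NiCl2 (cat.), degassed DMF/THF, rt → 50 °C; aq. work-up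
Reagents that add atoms: none
Why: Catalytic nickel, brought to the zerovalent state by CrCl2, should undergo oxidative addition at the C16–I bond and pass the alkenyl group on to chromium, so that the trivalent alkenylchromium species 20 is the working nucleophile; it adds to the C13 carbonyl to give the chromium alkoxide 21, which the aqueous work-up hydrolyses. The closest known reaction type is the intramolecular Nozaki–Hiyama–Kishi (Barbier-type) addition of an alkenyl iodide to a ketone, a known if slower relative of the aldehyde coupling. Ring D (C8–C15–C16–C13–C14) closes in the 5-exo-trig mode at the carbonyl carbon and completes the bicyclo[3.2.1]octane. C13 is the only new stereocentre and is set by geometry alone: C16 hangs from C15 on the β face of ring C and can reach C13 only from that face, which leaves the oxygen in the outward bridgehead position found in the target. The selectivity needed is chemoselectivity, namely carbonyl addition ahead of protonolysis of 20, of attack on the lactone or the C7 ester, of C12 epimerisation and of reductive loss of the C12 oxygen. It should be secured by the weak basicity and low reducing power of alkenylchromium reagents, by the silyl (not acyl) group on O12 and by the quaternary C8, which holds C16 within bonding distance of C13.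

Step 17
Reactants: 22 ring D-closed 13-hydroxy-16-methylene 12α-silyl ether
Product: 23 12α,13-dihydroxy 7-acid 2,3-acetonide
Conditions: Bu4NF, THF, rt → 40 °C; then aq. citric acid
Reagents that add atoms: none
Why: Fluoride-induced desilylation, in which fluoride cleaves the C12–O–Si bond and triggers β-elimination of the 2-(trimethylsilyl)ethyl ester (ethene and Me3SiF), so the hindered C7 acid is freed without hydroxide, which on a free 3-hydroxy-19,10-lactone would epimerise C3 by retro-aldol opening.

Step 18
Reactants: 23 12α,13-dihydroxy 7-acid 2,3-acetonide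
Product: 24 CNP0191054.1 (target)
Conditions: AcOH/H2O (4:1), 40 °C
Reagents that add atoms: none
Why: Acid-catalysed acetal hydrolysis, in which warm aqueous acetic acid should remove the isopropylidene group while leaving the lactone and the acid-sensitive 13-hydroxy-16-ene unit intact; no stereocentre is affected.

Compound list

1 | gibberellic acid (GA3) | C=C1C[C@]23C[C@@]1(O)CC[C@H]2[C@@]12C=C[C@H](O)[C@@](C)(C(=O)O1)[C@H]2[C@@H]3C(=O)O | starting material
2 | GA3 2-(trimethylsilyl)ethyl ester | C=C1C[C@]23C[C@@]1(O)CC[C@H]2[C@@]12C=C[C@H](O)[C@@](C)(C(=O)O1)[C@H]2[C@@H]3C(=O)OCC[Si](C)(C)C | intermediate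
3 | 16,17-diol of 2 (16-OH exo; not isolated) | OC[C@@]1(O)C[C@]23C[C@@]1(O)CC[C@H]2[C@@]12C=C[C@H](O)[C@@](C)(C(=O)O1)[C@H]2[C@@H]3C(=O)OCC[Si](C)(C)C | intermediate
4 | 16-oxo-17-nor ester (ring D 13-hydroxy-16-ketone) | O=C1C[C@]23C[C@@]1(O)CC[C@H]2[C@@]12C=C[C@H](O)[C@@](C)(C(=O)O1)[C@H]2[C@@H]3C(=O)OCC[Si](C)(C)C | intermediate
5 | 1β-chloro-3-deoxy-2-ene 16-oxo-17-nor ester | O=C1C[C@]23C[C@@]1(O)CC[C@H]2[C@@]12[C@H](Cl)C=C[C@@](C)(C(=O)O1)[C@H]2[C@@H]3C(=O)OCC[Si](C)(C)C | intermediate
6 | 3-deoxy-2-ene 16-oxo-17-nor ester | O=C1C[C@]23C[C@@]1(O)CC[C@H]2[C@@]12CC=C[C@@](C)(C(=O)O1)[C@H]2[C@@H]3C(=O)OCC[Si](C)(C)C | intermediate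
7 | 13,16-diol (16-OH endo) | O[C@H]1C[C@]23C[C@@]1(O)CC[C@H]2[C@@]12CC=C[C@@](C)(C(=O)O1)[C@H]2[C@@H]3C(=O)OCC[Si](C)(C)C | intermediate
8 | 13,16-seco keto aldehyde (13-ketone, CH2CHO on C8) | O=CC[C@]23CC(=O)CC[C@H]2[C@@]12CC=C[C@@](C)(C(=O)O1)[C@H]2[C@@H]3C(=O)OCC[Si](C)(C)C | intermediate
9 | keto alkyne (propargyl on C8) | C#CC[C@]23CC(=O)CC[C@H]2[C@@]12CC=C[C@@](C)(C(=O)O1)[C@H]2[C@@H]3C(=O)OCC[Si](C)(C)C | intermediate
10 | (Z)-2-iodoalkenyl-9-BBN adduct of 9 (not isolated) | I/C(=C\B4C5CCCC4CCC5)C[C@]23CC(=O)CC[C@H]2[C@@]12CC=C[C@@](C)(C(=O)O1)[C@H]2[C@@H]3C(=O)OCC[Si](C)(C)C | intermediate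
11 | 2-iodoallyl ketone, ring A 2-ene | C=C(I)C[C@]23CC(=O)CC[C@H]2[C@@]12CC=C[C@@](C)(C(=O)O1)[C@H]2[C@@H]3C(=O)OCC[Si](C)(C)C | intermediate
12 | 2β,3β-diol | C=C(I)C[C@]23CC(=O)CC[C@H]2[C@@]12C[C@H](O)[C@H](O)[C@@](C)(C(=O)O1)[C@H]2[C@@H]3C(=O)OCC[Si](C)(C)C | intermediate
13 | 2β,3β-acetonide | C=C(I)C[C@]23CC(=O)CC[C@H]2[C@@]12C[C@H](O5)[C@H](OC5(C)C)[C@@](C)(C(=O)O1)[C@H]2[C@@H]3C(=O)OCC[Si](C)(C)C | intermediate
14 | C13 trimethylsilyl enol ether (C12=C13) | C=C(I)C[C@]23CC(O[Si](C)(C)C)=CC[C@H]2[C@@]12C[C@H](O5)[C@H](OC5(C)C)[C@@](C)(C(=O)O1)[C@H]2[C@@H]3C(=O)OCC[Si](C)(C)C | intermediate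
15 | 12β,13β-epoxide of 14 (silyloxy epoxide; not isolated) | C=C(I)C[C@]23C[C@]4(O[Si](C)(C)C)O[C@@H]4C[C@H]2[C@@]12C[C@H](O5)[C@H](OC5(C)C)[C@@](C)(C(=O)O1)[C@H]2[C@@H]3C(=O)OCC[Si](C)(C)C | intermediate
16 | 12β-hydroxy 13-ketone | C=C(I)C[C@]23CC(=O)[C@H](O)C[C@H]2[C@@]12C[C@H](O5)[C@H](OC5(C)C)[C@@](C)(C(=O)O1)[C@H]2[C@@H]3C(=O)OCC[Si](C)(C)C | intermediate
17 | 12α-(4-nitrobenzoate) 13-ketone | C=C(I)C[C@]23CC(=O)[C@@H](OC(=O)c4ccc(cc4)[N+](=O)[O-])C[C@H]2[C@@]12C[C@H](O5)[C@H](OC5(C)C)[C@@](C)(C(=O)O1)[C@H]2[C@@H]3C(=O)OCC[Si](C)(C)C | intermediate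
18 | 12α-hydroxy 13-ketone | C=C(I)C[C@]23CC(=O)[C@@H](O)C[C@H]2[C@@]12C[C@H](O5)[C@H](OC5(C)C)[C@@](C)(C(=O)O1)[C@H]2[C@@H]3C(=O)OCC[Si](C)(C)C | intermediate
19 | 12α-(tert-butyldimethylsilyloxy) 13-ketone, 2-iodoallyl on C8 (key-step precursor) | C=C(I)C[C@]23CC(=O)[C@@H](O[Si](C)(C)C(C)(C)C)C[C@H]2[C@@]12C[C@H](O5)[C@H](OC5(C)C)[C@@](C)(C(=O)O1)[C@H]2[C@@H]3C(=O)OCC[Si](C)(C)C | intermediate
20 | alkenylchromium dichloride from 19 (not isolated) | C=C([Cr](Cl)Cl)C[C@]23CC(=O)[C@@H](O[Si](C)(C)C(C)(C)C)C[C@H]2[C@@]12C[C@H](O5)[C@H](OC5(C)C)[C@@](C)(C(=O)O1)[C@H]2[C@@H]3C(=O)OCC[Si](C)(C)C | intermediate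
21 | C13 chromium alkoxide of 22 (not isolated) | C=C1C[C@]23C[C@@]1(O[Cr](Cl)Cl)[C@@H](O[Si](C)(C)C(C)(C)C)C[C@H]2[C@@]12C[C@H](O5)[C@H](OC5(C)C)[C@@](C)(C(=O)O1)[C@H]2[C@@H]3C(=O)OCC[Si](C)(C)C | intermediate
22 | ring D-closed 13-hydroxy-16-methylene compound, 12α-silyl ether, 2,3-acetonide, C7 2-(trimethylsilyl)ethyl ester (key-step product) | C=C1C[C@]23C[C@@]1(O)[C@@H](O[Si](C)(C)C(C)(C)C)C[C@H]2[C@@]12C[C@H](O5)[C@H](OC5(C)C)[C@@](C)(C(=O)O1)[C@H]2[C@@H]3C(=O)OCC[Si](C)(C)C | intermediate
23 | 12α,13-dihydroxy 7-acid 2,3-acetonide | C=C1C[C@]23C[C@@]1(O)[C@@H](O)C[C@H]2[C@@]12C[C@H](O5)[C@H](OC5(C)C)[C@@](C)(C(=O)O1)[C@H]2[C@@H]3C(=O)O | intermediate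
24 | CNP0191054.1 (2β,3β,12α,13-tetrahydroxy 19,10-lactone 7-acid) | C=C1C[C@]23C[C@@]1(O)[C@@H](O)C[C@H]2[C@@]12C[C@H](O)[C@H](O)[C@@](C)(C(=O)O1)[C@H]2[C@@H]3C(=O)O | target

Total step count: 18. Longest linear sequence: 18 steps (one linear sequence from 1).

Steps most likely to fail

Step 16. Addition to the ketone may be slow, because ring C must take up the chair with the C15 arm axial, in which the 12α-silyloxy group and C10 are syn-axial; protonolysis of the alkenylchromium species (iodine replaced by hydrogen) could then overtake ring closure. The fallback sets out from 19 and replaces the nickel/chromium relay by an anionic Barbier-type (Parham) cyclisation: iodine–lithium exchange with tert-butyllithium (2 equiv, THF/Et2O, −100 °C) should give the alkenyllithium F1, which adds at once to the neighbouring C13 carbonyl to give the lithium alkoxide F2; aqueous NH4Cl quench brings the route back at 22.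

Step 4. Hydrogen transfer to the allyl radical may be poorly regioselective, with delivery at C3 leaving the C1=C2 isomer alongside the wanted C2=C3 alkene. The fallback sets out from 4 and bypasses 5: hydrogenation of the C1=C2 bond over Rh on Al2O3 (H2, EtOAc, rt) should give the 1,2-dihydro 3β-alcohol F3, and anti elimination of the axial 3β-hydroxyl with the axial 2α-hydrogen using Martin sulfurane (CH2Cl2, rt) can only run towards C2, since C4 is quaternary; the route is rejoined at 6.

Step 13. The activated C12 oxygen may be lost by elimination towards C11, or the hindered displacement may not proceed, so that C12 is not inverted. The fallback sets out from 14 and replaces the alcohol inversion by a halide displacement: N-bromosuccinimide (THF, −78 °C) should brominate the enol ether on the same open β face to give the 12β-bromo ketone F4, SN2 displacement with CsOAc and 18-crown-6 (DMF, rt) should give the 12α-acetate F5, and methanolysis (K2CO3, MeOH, 0 °C) brings the route back at 18.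

Further compounds

F1 | step 16 | alkenyllithium from 19 | C=C([Li])C[C@]23CC(=O)[C@@H](O[Si](C)(C)C(C)(C)C)C[C@H]2[C@@]12C[C@H](O5)[C@H](OC5(C)C)[C@@](C)(C(=O)O1)[C@H]2[C@@H]3C(=O)OCC[Si](C)(C)C
F2 | step 16 | C13 lithium alkoxide of 22 | C=C1C[C@]23C[C@@]1(O[Li])[C@@H](O[Si](C)(C)C(C)(C)C)C[C@H]2[C@@]12C[C@H](O5)[C@H](OC5(C)C)[C@@](C)(C(=O)O1)[C@H]2[C@@H]3C(=O)OCC[Si](C)(C)C
F3 | step 4 | 1,2-dihydro derivative of 4 (ring A saturated, 3β-OH) | O=C1C[C@]23C[C@@]1(O)CC[C@H]2[C@@]12CC[C@H](O)[C@@](C)(C(=O)O1)[C@H]2[C@@H]3C(=O)OCC[Si](C)(C)C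
F4 | step 13 | 12β-bromo 13-ketone | C=C(I)C[C@]23CC(=O)[C@H](Br)C[C@H]2[C@@]12C[C@H](O5)[C@H](OC5(C)C)[C@@](C)(C(=O)O1)[C@H]2[C@@H]3C(=O)OCC[Si](C)(C)C
F5 | step 13 | 12α-acetoxy 13-ketone | C=C(I)C[C@]23CC(=O)[C@@H](OC(C)=O)C[C@H]2[C@@]12C[C@H](O5)[C@H](OC5(C)C)[C@@](C)(C(=O)O1)[C@H]2[C@@H]3C(=O)OCC[Si](C)(C)C
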